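**Retrosynthetic overview**
1. Target 11 ⇒ methoxydioxolane 10 + the silyl ketene acetal of methyl acetate: the CH2CO2Me arm is put on C3 last, through the dioxolan-3-yl (peroxycarbenium) cation.
2. 10 ⇒ hemiketal 9 ⇒ enone 7 + H2O2: the key disconnection is the tertiary C5–O bond (enantioselective conjugate hydroperoxidation of a trisubstituted enone), followed in the same flask by C3–O hemiketal closure. This forms the only ring, the 1,2-dioxolane.
3. 7 ⇒ alkyne 5: syn-methylalumination and acylation of the terminal alkyne fix the E-enone.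
4. 5 ⇒ (R)-citronellal 1 + 4-phenyl-1-butene 2: 1 supplies the side-chain methyl stereocentre; cross-metathesis, hydrogenation and one-carbon alkyne homologation complete the chain.

The pseudoenantiomer of the cinchona primary amine that delivers H2O2 to the Si face of C4 of enone 7 (giving 4S) is fixed in a pilot run, and the route is written for it.

**Step 1**
Reactants: 1 (R)-citronellal; 2 4-phenyl-1-butene (3 equiv)
Product: 3 (3R)-3-methyl-9-phenylnon-6-enal (E/Z mixture)
Conditions: second-generation Hoveyda–Grubbs catalyst RuCl2(H2IMes)(=CH-C6H4-2-OiPr) (3 mol%), 1,4-benzoquinone (10 mol%), CH2Cl2, 40 °C, Ar sweep, 16 h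
Reagents that add atoms: none
Why: Olefin cross-metathesis in which excess terminal alkene 2 exchanges with the prenyl-type trisubstituted alkene of 1 and volatile isobutene leaves; the aldehyde and the C3 stereocentre (from the chiral pool) are not involved.

**Step 2**
Reactants: 3 (3R)-3-methyl-9-phenylnon-6-enal
Product: 4 (3R)-3-methyl-9-phenylnonanal
Conditions: H2 (1 atm), Pd/C (10 wt%, 5 mol% Pd), EtOAc, rt, 3 h
Reagents that add atoms: none
Why: Heterogeneous catalytic hydrogenation saturates the disubstituted alkene (removing the E/Z mixture), while an aliphatic aldehyde and the arene survive Pd/C at 1 atm in EtOAc.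

**Step 3**
Reactants: 4 (3R)-3-methyl-9-phenylnonanal
Product: 5 (4R)-4-methyl-10-phenyldec-1-yne
Conditions: dimethyl (1-diazo-2-oxopropyl)phosphonate (1.3 equiv), K2CO3 (2 equiv), MeOH, 0 °C to rt, 12 h
Reagents that add atoms: dimethyl (1-diazo-2-oxopropyl)phosphonate, CC(=O)C(=[N+]=[N-])P(=O)(OC)OC
Why: Ohira–Bestmann (Seyferth–Gilbert) homologation turns the aldehyde into the terminal alkyne under mild carbonate conditions; the stereocentre is β to the carbonyl and cannot epimerise.

**Step 4**
Reactants: 5 (4R)-4-methyl-10-phenyldec-1-yne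
Product: 7 (3E,6R)-4,6-dimethyl-12-phenyldodec-3-en-2-one, via alkenylalane 6 (not isolated)
Conditions: Me3Al (2 equiv), Cp2ZrCl2 (20 mol%), CH2Cl2, 0 °C to rt, 12 h; volatiles and excess Me3Al removed in vacuo; then AcCl (1.5 equiv), Pd(PPh3)4 (5 mol%), THF, 0 °C to rt, 2 h
Reagents that add atoms: trimethylaluminium, C[Al](C)C; acetyl chloride, CC(=O)Cl
Why: Negishi zirconium-catalysed carboalumination adds Me and Al syn across the alkyne (Me on the internal carbon), and palladium-catalysed acylation of the alkenyl–Al bond proceeds with retention, so the enone is formed as the E isomer only.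

**Step 5**
Reactants: 7 (3E,6R)-4,6-dimethyl-12-phenyldodec-3-en-2-one
Product: 9 (5S)-3,5-dimethyl-5-[(2R)-2-methyl-8-phenyloctyl]-1,2-dioxolan-3-ol, via hydroperoxy ketone 8 (not isolated)
Conditions: 9-amino-9-deoxy-epi-quinidine or 9-amino-9-deoxy-epi-quinine (20 mol%; pseudoenantiomer chosen for the (4S)-hydroperoxide), CCl3CO2H (40 mol%), 50% aq. H2O2 (5 equiv), 1,4-dioxane, 32 °C, 48 h
Reagents that add atoms: hydrogen peroxide, OO
Why: Proposed new method: the cinchona primary amine condenses with the hindered ketone to give an iminium ion of the trisubstituted enone, the protonated quinuclidine hydrogen-bonds H2O2 and steers this α-effect nucleophile to the Si face of the fully substituted C4, which creates the tertiary C–O stereocentre (4S in 8, 5S in 9), and after hydrolysis the hydroperoxy ketone 8 closes to the five-membered peroxyhemiketal 9, which takes it out of the retro-addition equilibrium (achiral H2O2 addition to mesityl oxide gives the same kind of cyclic hemiketal); the closest known reaction type is the cinchona-primary-amine-catalysed hydroperoxidation of β-monosubstituted acyclic enones with H2O2 (and the epoxidation of 3-substituted cyclohexenones, which shows that H2O2 adds to a disubstituted β-carbon under this catalysis), not yet shown for acyclic β,β-disubstituted enones giving a tertiary peroxide.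

**Step 6**
Reactants: 9 (5S)-3,5-dimethyl-5-[(2R)-2-methyl-8-phenyloctyl]-1,2-dioxolan-3-ol
Product: 10 (5S)-3-methoxy-3,5-dimethyl-5-[(2R)-2-methyl-8-phenyloctyl]-1,2-dioxolane (both C3 epimers)
Conditions: MeOH, TsOH·H2O (5 mol%), 3 Å molecular sieves, rt, 12 h
Reagents that add atoms: methanol, CO
Why: Acid-catalysed peroxyketalisation (Fischer-type exchange of the hemiketal OH for OMe); C5 is not touched, and the C3 mixture does not matter because C3 is ionised again in step 7.

**Step 7**
Reactants: 10 (5S)-3-methoxy-3,5-dimethyl-5-[(2R)-2-methyl-8-phenyloctyl]-1,2-dioxolane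
Product: 11 methyl 2-[(3R,5S)-3,5-dimethyl-5-[(2R)-2-methyl-8-phenyloctyl]-1,2-dioxolan-3-yl]acetate
Conditions: CH2=C(OMe)OSiMe3 (3 equiv), Me3SiOTf (0.3 equiv), CH2Cl2, −78 °C, 1 h; sat. NaHCO3; SiO2 chromatography to remove the C3 epimer
Reagents that add atoms: 1-methoxy-1-(trimethylsilyloxy)ethene, C=C(OC)O[Si](C)(C)C
Why: Mukaiyama-type Lewis-acid substitution of an alkoxydioxolane: Me3SiOTf ionises the methoxy group to a planar peroxycarbenium ion, and the silyl ketene acetal attacks it preferentially anti to the larger C5 substituent (the branched octyl chain), which puts CH2CO2Me trans to that chain (3R); the selectivity is expected to be modest and the minor C3 epimer is separated.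

**Compound list**
1 | (R)-(+)-citronellal, (3R)-3,7-dimethyloct-6-enal | O=CC[C@H](C)CCC=C(C)C | starting material
2 | 4-phenyl-1-butene (but-3-en-1-ylbenzene) | C=CCCc1ccccc1 | starting material
3 | (3R)-3-methyl-9-phenylnon-6-enal (E/Z mixture, alkene geometry left open) | O=CC[C@H](C)CCC=CCCc1ccccc1 | intermediate
4 | (3R)-3-methyl-9-phenylnonanal | O=CC[C@H](C)CCCCCCc1ccccc1 | intermediate
5 | (4R)-4-methyl-10-phenyldec-1-yne | C#CC[C@H](C)CCCCCCc1ccccc1 | intermediate
6 | dimethyl[(1E,4R)-2,4-dimethyl-10-phenyldec-1-en-1-yl]alumane (alkenylalane, not isolated) | C[Al](C)/C=C(\C)C[C@H](C)CCCCCCc1ccccc1 | intermediate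
7 | (3E,6R)-4,6-dimethyl-12-phenyldodec-3-en-2-one | CC(=O)/C=C(\C)C[C@H](C)CCCCCCc1ccccc1 | intermediate
8 | (4S,6R)-4-hydroperoxy-4,6-dimethyl-12-phenyldodecan-2-one (not isolated) | CC(=O)C[C@](C)(C[C@H](C)CCCCCCc1ccccc1)OO | intermediate
9 | (5S)-3,5-dimethyl-5-[(2R)-2-methyl-8-phenyloctyl]-1,2-dioxolan-3-ol (both C3 epimers) | CC1(O)C[C@](C)(C[C@H](C)CCCCCCc2ccccc2)OO1 | intermediate
10 | (5S)-3-methoxy-3,5-dimethyl-5-[(2R)-2-methyl-8-phenyloctyl]-1,2-dioxolane (both C3 epimers) | COC1(C)C[C@](C)(C[C@H](C)CCCCCCc2ccccc2)OO1 | intermediate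
11 | methyl 2-[(3R,5S)-3,5-dimethyl-5-[(2R)-2-methyl-8-phenyloctyl]-1,2-dioxolan-3-yl]acetate | COC(=O)C[C@@]1(C)C[C@](C)(C[C@H](C)CCCCCCc2ccccc2)OO1 | target

**Step count**
Total steps: 7. Longest linear sequence: 7 (from 1).

**Steps most likely to fail**

Step 5 (the proposed new hydroperoxidation). The risks are slow iminium formation on the hindered enone, E/Z scrambling of 7 through the dienamine (which would erode selectivity), and closure of the adduct to the epoxide. The fallback uses known chemistry, sets out from 7 and comes back at 10. Luche reduction (NaBH4, CeCl3·7H2O, MeOH, 0 °C) gives (3E,6R)-4,6-dimethyl-12-phenyldodec-3-en-2-ol F1. Mukaiyama–Isayama peroxidation (Co(thd)2 10 mol%, thd = 2,2,6,6-tetramethylheptane-3,5-dionate, O2 1 atm, Et3SiH, 1,2-dichloroethane, rt) adds H to C3 and the silylperoxy group to the tertiary carbon, giving (6R)-4,6-dimethyl-12-phenyl-4-[(triethylsilyl)peroxy]dodecan-2-ol F2. Dess–Martin periodinane with NaHCO3 in CH2Cl2 gives (6R)-4,6-dimethyl-12-phenyl-4-[(triethylsilyl)peroxy]dodecan-2-one F3. Catalytic HCl in MeOH removes silicon, closes the ring and forms the methyl peroxyketal, giving 10 together with its C5 epimer (5R)-3-methoxy-3,5-dimethyl-5-[(2R)-2-methyl-8-phenyloctyl]-1,2-dioxolane F4. This path gives no control at C5; 10 and F4 are diastereomers because of the fixed side-chain centre and are separated by preparative HPLC, here or after step 7.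

Step 7 (C3 substitution). The risks are low diastereoselectivity at C3 (methyl versus branched alkyl at C5 is a small bias) and Lewis-acid cleavage of the peroxide. The fallback sets out from 10 and comes back at 11. Allyltrimethylsilane with TiCl4 in CH2Cl2 at −78 °C, the best-documented nucleophile for alkoxydioxolanes, gives (3S,5S)-3,5-dimethyl-5-[(2R)-2-methyl-8-phenyloctyl]-3-(prop-2-en-1-yl)-1,2-dioxolane F5, whose C3 epimer is removed at this stage. Ozonolysis (O3, CH2Cl2/MeOH, −78 °C, then Me2S) gives 2-[(3R,5S)-3,5-dimethyl-5-[(2R)-2-methyl-8-phenyloctyl]-1,2-dioxolan-3-yl]acetaldehyde F6. Pinnick oxidation (NaClO2, NaH2PO4, 2-methyl-2-butene, t-BuOH/H2O) gives 2-[(3R,5S)-3,5-dimethyl-5-[(2R)-2-methyl-8-phenyloctyl]-1,2-dioxolan-3-yl]acetic acid F7. Me3SiCHN2 in MeOH/toluene then gives 11.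

Step 1 (cross-metathesis on a trisubstituted alkene). The risks are low conversion of the prenyl-type alkene and dominant self-metathesis of 2. The fallback builds the same bond by olefination, sets out from 1 and comes back at 3. HC(OMe)3 with catalytic TsOH in MeOH gives (6R)-8,8-dimethoxy-2,6-dimethyloct-2-ene F8. Ozonolysis (O3, CH2Cl2/MeOH, −78 °C, then Me2S) gives (4R)-6,6-dimethoxy-4-methylhexanal F9. Wittig reaction with (3-phenylpropyl)triphenylphosphonium bromide and NaN(SiMe3)2 in THF (−78 °C to rt) gives (3R,6Z)-1,1-dimethoxy-3-methyl-9-phenylnon-6-ene F10. Aqueous HCl in THF releases the aldehyde, giving 3 (Z-rich), which goes on to step 2 unchanged.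

**Further compounds**
F1 | step 5 | (3E,6R)-4,6-dimethyl-12-phenyldodec-3-en-2-ol (both C2 epimers) | CC(O)/C=C(\C)C[C@H](C)CCCCCCc1ccccc1
F2 | step 5 | (6R)-4,6-dimethyl-12-phenyl-4-[(triethylsilyl)peroxy]dodecan-2-ol (mixture at C2 and C4) | CC(O)CC(C)(OO[Si](CC)(CC)CC)C[C@H](C)CCCCCCc1ccccc1
F3 | step 5 | (6R)-4,6-dimethyl-12-phenyl-4-[(triethylsilyl)peroxy]dodecan-2-one (both C4 epimers) | CC(=O)CC(C)(OO[Si](CC)(CC)CC)C[C@H](C)CCCCCCc1ccccc1
F4 | step 5 | (5R)-3-methoxy-3,5-dimethyl-5-[(2R)-2-methyl-8-phenyloctyl]-1,2-dioxolane (both C3 epimers) | COC1(C)C[C@@](C)(C[C@H](C)CCCCCCc2ccccc2)OO1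
F5 | step 7 | (3S,5S)-3,5-dimethyl-5-[(2R)-2-methyl-8-phenyloctyl]-3-(prop-2-en-1-yl)-1,2-dioxolane | C=CC[C@@]1(C)C[C@](C)(C[C@H](C)CCCCCCc2ccccc2)OO1
F6 | step 7 | 2-[(3R,5S)-3,5-dimethyl-5-[(2R)-2-methyl-8-phenyloctyl]-1,2-dioxolan-3-yl]acetaldehyde | O=CC[C@@]1(C)C[C@](C)(C[C@H](C)CCCCCCc2ccccc2)OO1
F7 | step 7 | 2-[(3R,5S)-3,5-dimethyl-5-[(2R)-2-methyl-8-phenyloctyl]-1,2-dioxolan-3-yl]acetic acid | OC(=O)C[C@@]1(C)C[C@](C)(C[C@H](C)CCCCCCc2ccccc2)OO1
F8 | step 1 | (6R)-8,8-dimethoxy-2,6-dimethyloct-2-ene | COC(OC)C[C@H](C)CCC=C(C)C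
F9 | step 1 | (4R)-6,6-dimethoxy-4-methylhexanal | COC(OC)C[C@H](C)CCC=O
F10 | step 1 | (3R,6Z)-1,1-dimethoxy-3-methyl-9-phenylnon-6-ene | COC(OC)C[C@H](C)CC/C=C\CCc1ccccc1
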